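The pendant resorcinol ring (C1'–C6', bonded through C1' to C3 of the benzofuran) is disconnected at C1'–C6'. Its oxygens on C3' and C5' and its carbons on C1', C4' and C6' are the imprint of a 1,3,5-triketone. One base-mediated intramolecular aldol condensation of the ethyl-ketone methylene (C6') onto the benzofuran-3-yl ketone (C1'), followed by dehydration and enolization, therefore builds the whole arene with both methyl groups in place. The precursor is the 6-O-benzyl 3-(4-methyl-3,5-dioxoheptanoyl)benzofuran 14 carrying the methyl propanoate chain. It is assembled by acylating the dianion of 3-methylhexane-2,4-dione with a benzofuran-3-carbonyl chloride, itself made by carbonylative annulation of an o-alkynylphenol.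

Key step: step 10

Remark: the target SMILES carries no stereodescriptor, so the C3–C1' biaryl axis is treated as stereochemically undefined; 11, 14 and 15 are racemic or diastereomeric, largely enolized mixtures whose sp3 centres vanish on aromatization.

Step 1
Reactants: 1 3,5-dimethoxytoluene
Product: 2 1-iodo-2,4-dimethoxy-6-methylbenzene
Conditions: NIS (1.05 equiv), cat. CF3CO2H, MeCN, rt
Reagents that add atoms: N-iodosuccinimide, O=C1CCC(=O)N1I
Why: Electrophilic aromatic iodination goes to the carbon ortho to one methoxy group and para to the other (two equivalent sites), the position between the two methoxy groups being shielded, so a single mono-iodide should form with iodine next to the methyl group.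

Step 2
Reactants: 2 1-iodo-2,4-dimethoxy-6-methylbenzene
Product: 3 4-iodo-5-methylbenzene-1,3-diol
Conditions: BBr3 (3 equiv), CH2Cl2, −78 °C to rt; ice-water quench
Reagents that add atoms: none
Why: Lewis-acid ether cleavage, in which BBr3 complexes each methoxy oxygen and bromide removes the methyl group by SN2, leaves the aryl iodide untouched at low temperature.

Step 3
Reactants: 3 4-iodo-5-methylbenzene-1,3-diol
Product: 4 5-(benzyloxy)-2-iodo-3-methylphenol
Conditions: BnBr (1.0 equiv), K2CO3 (1.1 equiv), acetone, rt
Reagents that add atoms: benzyl bromide, BrCc1ccccc1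
Why: In this Williamson ether synthesis with one equivalent of electrophile, the hydroxyl next to iodine is shielded and its phenoxide is less nucleophilic, so the remote hydroxyl should be alkylated preferentially, as is usual for 4-haloresorcinols, and the dibenzyl ether is separable.

Step 4
Reactants: 4 5-(benzyloxy)-2-iodo-3-methylphenol; 5 methyl pent-4-ynoate
Product: 6 methyl 5-[4-(benzyloxy)-2-hydroxy-6-methylphenyl]pent-4-ynoate
Conditions: PdCl2(PPh3)2 (3 mol %), CuI (5 mol %), Et3N, THF, rt, degassed
Reagents that add atoms: none
Why: Sonogashira coupling of an aryl iodide proceeds at room temperature in the presence of a free phenol and an ester, and the mild temperature should keep the o-alkynylphenol from cyclizing without carbonylation.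

Step 5
Reactants: 6 methyl 5-[4-(benzyloxy)-2-hydroxy-6-methylphenyl]pent-4-ynoate
Product: 7 methyl 6-(benzyloxy)-2-(3-methoxy-3-oxopropyl)-4-methyl-1-benzofuran-3-carboxylate
Conditions: PdI2 (5 mol %), thiourea (5 mol %), CBr4, Cs2CO3, CO (1 atm), MeOH, 40 °C
Reagents that add atoms: carbon monoxide, [C-]#[O+]; methanol, CO
Why: In this cyclization–alkoxycarbonylation of an o-alkynylphenol (carbonylative heteroannulation), the phenoxide adds anti across the alkyne bound to divalent palladium in a 5-endo-dig sense, CO inserts into the C3–Pd bond and methanolysis releases the 3-ester, while CBr4 returns zerovalent palladium to the divalent state.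

Step 6
Reactants: 7 methyl 6-(benzyloxy)-2-(3-methoxy-3-oxopropyl)-4-methyl-1-benzofuran-3-carboxylate
Product: 8 6-(benzyloxy)-2-(2-carboxyethyl)-4-methyl-1-benzofuran-3-carboxylic acid
Conditions: KOH (6 equiv), MeOH–H2O, reflux; then aq. HCl, 0 °C
Reagents that add atoms: potassium hydroxide, [K+].[OH-]
Why: Saponification cleaves both methyl esters, heating being needed because the C3 ester is shielded by the C2 chain and the peri C4 methyl group, while the benzyl ether and the benzofuran are inert to hydroxide.

Step 7
Reactants: 8 6-(benzyloxy)-2-(2-carboxyethyl)-4-methyl-1-benzofuran-3-carboxylic acid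
Product: 9 6-(benzyloxy)-2-(3-methoxy-3-oxopropyl)-4-methyl-1-benzofuran-3-carboxylic acid
Conditions: MeOH, cat. H2SO4, rt
Reagents that add atoms: methanol, CO
Why: Fischer esterification at room temperature should esterify only the unhindered aliphatic acid, because the C3 acid is flanked on both sides and conjugated with the furan oxygen and so resists addition of methanol.

Step 8
Reactants: 10 hexane-2,4-dione
Product: 11 3-methylhexane-2,4-dione
Conditions: MeI (1.05 equiv), K2CO3, acetone, reflux; distillation
Reagents that add atoms: iodomethane, CI
Why: C-alkylation of the β-diketone enolate at the doubly activated C3 with iodomethane under carbonate conditions is the standard entry to 3-alkyl-2,4-diones, and minor O-methyl and dimethyl by-products are removed by distillation.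

Step 9
Reactants: 9 6-(benzyloxy)-2-(3-methoxy-3-oxopropyl)-4-methyl-1-benzofuran-3-carboxylic acid; 11 3-methylhexane-2,4-dione
Product: 14 methyl 3-[6-(benzyloxy)-4-methyl-3-(4-methyl-3,5-dioxoheptanoyl)-1-benzofuran-2-yl]propanoate, via acid chloride 12 (not isolated), via dilithium dianion 13 (not isolated)
Conditions: 9, (COCl)2, cat. DMF, CH2Cl2, 0 °C to rt, evaporate; separately 11 (3 equiv), LiN(i-Pr)2 (6 equiv), THF, −78 to 0 °C; add 12 at −78 °C, warm to −30 °C; AcOH quench
Reagents that add atoms: none
Why: In this Claisen-type C-acylation at the terminal carbon of a β-diketone 1,3-dianion, the acid chloride outcompetes the aliphatic methyl ester at low temperature, the less substituted methyl terminus is the one deprotonated, and surplus dianion deprotonates the product triketone so that it is not acylated again.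

Step 10
Reactants: 14 methyl 3-[6-(benzyloxy)-4-methyl-3-(4-methyl-3,5-dioxoheptanoyl)-1-benzofuran-2-yl]propanoate
Product: 16 methyl 3-[6-(benzyloxy)-3-(3,5-dihydroxy-2,4-dimethylphenyl)-4-methyl-1-benzofuran-2-yl]propanoate, via cyclic aldol adduct 15 (not isolated)
Conditions: NaOMe (6 equiv), MeOH, reflux; then HCl/MeOH to pH 1, rt
Reagents that add atoms: none
Why: Excess methoxide turns 14 into its enolates, and in the small equilibrium fraction that is enolized across C3'–C5' and deprotonated once more at C6', the C6' carbon adds to the still free C1' ketone to give aldol 15, which loses water by E1cB and tautomerizes at C3' and C5' to the resorcinol bis-phenoxide, an irreversible aromatization that drains the reversible enolate equilibria. The closest known reaction type is the base-mediated cyclization of 1,3,5-triketones to resorcinols used as polyketide model chemistry. The one ring is closed in a 6-(enolexo)-exo-trig mode, and the sp3 centres of 14 and 15 are erased on aromatization, so no stereocentre has to be controlled. The step needs carbon rather than oxygen cyclization, which the basic medium should secure because 4-pyranone formation depends on acid-promoted dehydration of a hemiketal. It also needs the C6'-to-C1' pairing, which the chain secures because any other combination of an enolizable chain carbon with a chain carbonyl would produce a cyclobutane, while the far less acidic ester α-carbon could only give a strained cyclopenta-fused aldol that reverts. Methoxide in methanol makes ester exchange degenerate, and the acidic methanol quench re-esterifies any acid formed by the water released.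

Step 11
Reactants: 16 methyl 3-[6-(benzyloxy)-3-(3,5-dihydroxy-2,4-dimethylphenyl)-4-methyl-1-benzofuran-2-yl]propanoate
Product: 17 Talarominine A, methyl 3-[3-(3,5-dihydroxy-2,4-dimethylphenyl)-6-hydroxy-4-methyl-1-benzofuran-2-yl]propanoate
Conditions: H2 (1 atm), 10% Pd/C, EtOAc–MeOH, rt
Reagents that add atoms: none
Why: Catalytic hydrogenolysis cleaves the benzylic C–O bond of the aryl benzyl ether, while the tetrasubstituted C2=C3 bond of the benzofuran, the arenes, the phenols and the methyl ester should not be reduced at one atmosphere and room temperature.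

Compound list
1 | 3,5-dimethoxytoluene (1,3-dimethoxy-5-methylbenzene) | COc1cc(C)cc(OC)c1 | starting material
2 | 1-iodo-2,4-dimethoxy-6-methylbenzene | COc1cc(C)c(I)c(OC)c1 | intermediate
3 | 4-iodo-5-methylbenzene-1,3-diol | Oc1cc(C)c(I)c(O)c1 | intermediate
4 | 5-(benzyloxy)-2-iodo-3-methylphenol | Oc1cc(OCc2ccccc2)cc(C)c1I | intermediate
5 | methyl pent-4-ynoate | COC(=O)CCC#C | starting material
6 | methyl 5-[4-(benzyloxy)-2-hydroxy-6-methylphenyl]pent-4-ynoate | COC(=O)CCC#Cc1c(C)cc(OCc2ccccc2)cc1O | intermediate
7 | methyl 6-(benzyloxy)-2-(3-methoxy-3-oxopropyl)-4-methyl-1-benzofuran-3-carboxylate | COC(=O)CCc1oc2cc(OCc3ccccc3)cc(C)c2c1C(=O)OC | intermediate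
8 | 6-(benzyloxy)-2-(2-carboxyethyl)-4-methyl-1-benzofuran-3-carboxylic acid | OC(=O)CCc1oc2cc(OCc3ccccc3)cc(C)c2c1C(=O)O | intermediate
9 | 6-(benzyloxy)-2-(3-methoxy-3-oxopropyl)-4-methyl-1-benzofuran-3-carboxylic acid | COC(=O)CCc1oc2cc(OCc3ccccc3)cc(C)c2c1C(=O)O | intermediate
10 | hexane-2,4-dione | CCC(=O)CC(C)=O | starting material
11 | 3-methylhexane-2,4-dione (racemic, enolizable) | CCC(=O)C(C)C(C)=O | intermediate
12 | methyl 3-[6-(benzyloxy)-3-(chlorocarbonyl)-4-methyl-1-benzofuran-2-yl]propanoate (not isolated) | COC(=O)CCc1oc2cc(OCc3ccccc3)cc(C)c2c1C(Cl)=O | intermediate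
13 | dilithium 3-methylhexa-1,3-diene-2,4-diolate, the 1,3-dianion of 11 (not isolated, alkene geometry undefined) | [Li+].[Li+].C=C([O-])C(C)=C([O-])CC | intermediate
14 | methyl 3-[6-(benzyloxy)-4-methyl-3-(4-methyl-3,5-dioxoheptanoyl)-1-benzofuran-2-yl]propanoate (racemic, largely enolized; key-step precursor) | COC(=O)CCc1oc2cc(OCc3ccccc3)cc(C)c2c1C(=O)CC(=O)C(C)C(=O)CC | intermediate
15 | methyl 3-[6-(benzyloxy)-3-(1-hydroxy-2,4-dimethyl-3,5-dioxocyclohexyl)-4-methyl-1-benzofuran-2-yl]propanoate (mixture of diastereomers, not isolated) | COC(=O)CCc1oc2cc(OCc3ccccc3)cc(C)c2c1C1(O)CC(=O)C(C)C(=O)C1C | intermediate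
16 | methyl 3-[6-(benzyloxy)-3-(3,5-dihydroxy-2,4-dimethylphenyl)-4-methyl-1-benzofuran-2-yl]propanoate (key-step product) | COC(=O)CCc1oc2cc(OCc3ccccc3)cc(C)c2c1-c1cc(O)c(C)c(O)c1C | intermediate
17 | Talarominine A, methyl 3-[3-(3,5-dihydroxy-2,4-dimethylphenyl)-6-hydroxy-4-methyl-1-benzofuran-2-yl]propanoate | COC(=O)CCc1oc2cc(O)cc(C)c2c1-c1cc(O)c(C)c(O)c1C | target

Total step count: 11. Longest linear sequence: 10 steps (steps 1–7 and 9–11, from 1 to 17); step 8 is a one-step side branch.

Steps most likely to fail

Step 10 (ring closure). The addition to the hindered C1' ketone, which is deactivated as a vinylogous ester, may be slow. Prolonged heating could then let retro-Claisen cleavage of the chain, saponification by the released water, or pyranone formation on work-up take over. The fallback gives up the ester before ring closure so that far more forcing hydroxide conditions become available. It sets out from 14: saponification (aq. LiOH, THF, rt) would give 3-[6-(benzyloxy)-4-methyl-3-(4-methyl-3,5-dioxoheptanoyl)-1-benzofuran-2-yl]propanoic acid F1. Its carboxylate, inert as a spectator, would be heated in 2 M aqueous KOH at 90 °C, the classical medium for triketone-to-resorcinol closure, to give 3-[6-(benzyloxy)-3-(3,5-dihydroxy-2,4-dimethylphenyl)-4-methyl-1-benzofuran-2-yl]propanoic acid F2 after acidification. Fischer esterification (MeOH, cat. H2SO4, rt) would come back to the route at 16.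

Step 9 (dianion acylation). O-acylation or double acylation of the dianion may compete. Attack at the shielded acyl chloride may also be sluggish enough for the dianion to consume the side-chain ester. Acylation at the ethyl terminus of 13 would not be a loss, since that regioisomeric triketone is expected to fold to the same arene 16. The fallback replaces acylation by aldol addition followed by oxidation and sets out from acid chloride 12. Reduction with LiAlH(Ot-Bu)3 (THF, −78 °C) would give methyl 3-[6-(benzyloxy)-3-formyl-4-methyl-1-benzofuran-2-yl]propanoate F3. Aldol addition of dianion 13 (THF, −78 °C), with the aldehyde far more electrophilic than the ester, would give methyl 3-[6-(benzyloxy)-3-(1-hydroxy-4-methyl-3,5-dioxoheptyl)-4-methyl-1-benzofuran-2-yl]propanoate F4. Oxidation of this benzylic-type carbinol with MnO2 (CH2Cl2, rt) would come back to the route at 14.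

Step 3 (mono-benzylation). Discrimination between the two hydroxyls may be insufficient, giving over-alkylation and alkylation at the oxygen next to iodine. The fallback postpones protection until ring closure has consumed one hydroxyl and sets out from 3. Sonogashira coupling with 5 (PdCl2(PPh3)2, CuI, Et3N, THF, rt) would give methyl 5-(2,4-dihydroxy-6-methylphenyl)pent-4-ynoate F5. Cyclization–methoxycarbonylation as in step 5 would give methyl 6-hydroxy-2-(3-methoxy-3-oxopropyl)-4-methyl-1-benzofuran-3-carboxylate F6, which has a single hydroxyl left. Benzylation (BnBr, K2CO3, acetone) would come back to the route at 7.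

Further compounds
F1 | step 10 | 3-[6-(benzyloxy)-4-methyl-3-(4-methyl-3,5-dioxoheptanoyl)-1-benzofuran-2-yl]propanoic acid | OC(=O)CCc1oc2cc(OCc3ccccc3)cc(C)c2c1C(=O)CC(=O)C(C)C(=O)CC
F2 | step 10 | 3-[6-(benzyloxy)-3-(3,5-dihydroxy-2,4-dimethylphenyl)-4-methyl-1-benzofuran-2-yl]propanoic acid | OC(=O)CCc1oc2cc(OCc3ccccc3)cc(C)c2c1-c1cc(O)c(C)c(O)c1C
F3 | step 9 | methyl 3-[6-(benzyloxy)-3-formyl-4-methyl-1-benzofuran-2-yl]propanoate | COC(=O)CCc1oc2cc(OCc3ccccc3)cc(C)c2c1C=O
F4 | step 9 | methyl 3-[6-(benzyloxy)-3-(1-hydroxy-4-methyl-3,5-dioxoheptyl)-4-methyl-1-benzofuran-2-yl]propanoate (mixture of diastereomers) | COC(=O)CCc1oc2cc(OCc3ccccc3)cc(C)c2c1C(O)CC(=O)C(C)C(=O)CC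
F5 | step 3 | methyl 5-(2,4-dihydroxy-6-methylphenyl)pent-4-ynoate | COC(=O)CCC#Cc1c(C)cc(O)cc1O
F6 | step 3 | methyl 6-hydroxy-2-(3-methoxy-3-oxopropyl)-4-methyl-1-benzofuran-3-carboxylate | COC(=O)CCc1oc2cc(O)cc(C)c2c1C(=O)OC
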